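## Analysis of the target

Target **37** is a cis-fused decalin of the eremophilane type. Locants used throughout: ring A = C1, C2, C3, C4, C5, C10; ring B = C5, C6, C7, C8, C9, C10; C11 is the exocyclic carbon on C7 and carries C12 (CH2OH) and C13 (CH3); C14 is the methyl on C5, C15 the methyl on C4; β is the face of C14. O3 is acylated by (2E,4E,6E)-5-methyldodeca-2,4,6-trienoic acid.

There are five stereocentres, (3R,4R,5R,9R,10S). C4 and C5 carry cis (β) methyls, C5 is quaternary, H10 is β (cis fusion), O3 is α (trans to C15), and the C9 hydroxyl is β (cis to H10).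

Ring B holds a C8 ketone between the C9 carbinol (an α-ketol) and the tetrasubstituted exocyclic C7=C11 bond, whose CH2OH is cis to the ketone (Z).

The Z-γ-hydroxy-enone can close to a hemiketal and lose water to a furan under acid. The α-ketol can epimerise or undergo ketol shift under base. The trienoate does not tolerate hydride, strong base or light, so the ester must go on late and the last unmasking must be neutral.

The hard points are the four contiguous centres C3, C4, C5, C10 around a quaternary carbon, and the geometry of a tetrasubstituted alkene that no simple condensation controls.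

The plan rests on one feature: C3, C4, C5 and C10 all lie on ring A, and the cis methyls on C4 and C5 are exactly the cis methyls of a tiglyl (E-2-methylbut-2-enoyl) group. With a carbonyl at C6, C4=C5 is a dienophile, C3–C2–C1–C10 is a 1-oxygenated diene, and the chain C6–C9 that links them is ring B.

The price is that the cycloadduct has its carbonyl on C6. It must be moved to C8, and the C7=C11 geometry is then secured through a lactone ring.

## Retrosynthetic reasoning

**O3–acyl bond (37 ⇒ 36 ⇒ 30 + 34).** The trienoate is the most fragile part, so the ester bond is cut first. In the forward direction acid **34** acylates the C3 alcohol **30** while O9 and O12 are masked as allyl carbonates. These come off under neutral conditions, which the furan-prone hydroxy-enone and the α-ketol require. The C3 hydroxyl is freed from the silyl ether that entered with the diene.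

**Side chain (34 ⇒ 33 ⇒ 31 + 32).** The C4=C5 bond of the acid is cut in a vinylogous Horner–Wadsworth–Emmons sense. Enone **31** already contains the E-configured C6=C7 bond and the methyl-bearing carbon, and phosphonate **32** supplies C1–C4.

**C9–O bond (29 ⇒ 28 ⇒ 26).** The C9 hydroxyl is removed back to ketone **26**. Forward, the α′ enolate of the alkylidene ketone is oxidised. This is placed after the side chain is complete because only then is C9 the sole kinetically accessible α-position, and ring A shields one face.

**Geometry of C7=C11 (26 ⇒ 25 ⇒ 24 ⇒ 23).** C12 and O8 are cis across the double bond, so they are the two ends of a butenolide. Reduction of lactone **23** must give the Z-diol **24**, whose primary hydroxyl is protected (**25**) and whose secondary hydroxyl is oxidised. The ring, not a condensation, fixes the geometry.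

**C7–C11 bond (23 ⇒ 21 ⇒ 19 ⇒ 16 + 17).** The butenolide is opened to a hydroxy lactone and then to the aldol adduct of pyruvate **17** with the C7 enolate of an 8-ketone. That enolate is made regiospecifically by conjugate reduction of enone **16**, which a ketone with two α-methylene groups could not deliver by deprotonation.

**Carbonyl transposition (16 ⇒ 15 ⇒ 13 ⇒ 12 ⇒ 10).** The C8 carbonyl is traced back to the C6 carbonyl through allylic alcohol **15**, epoxy ketone **13** and enone **12**. C5 is quaternary, so **10** can only be dehydrogenated toward C7/C8, and the epoxy-ketone-to-allylic-alcohol shift moves the oxygen from C6 to C8.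

**C1–C2 saturation (10 ⇒ 9).** The ring A alkene of **9** has no further use and is hydrogenated at once.

**Key disconnection (9 ⇒ 8).** C3–C4 and C5–C10 are cut together. This opens both rings and converts four stereocentres into three alkene geometries (E tiglyl, E,E diene) plus one catalyst-controlled face. Forward, trienone **8** must cyclise endo, with the tether carbonyl under the diene.

**C5–C6 bond (8 ⇒ 5 + 6, via 7).** The tiglyl ketone is cut at the acyl–vinyl bond. Bromide **6** fixes the cis methyls, and N-methoxy-N-methylamide **5** stops the addition at the ketone. The amide, unlike a ketone, also survives the silylation that makes the diene.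

**Diene and chain (5 ⇒ 4 ⇒ 2 + 3; 2 ⇒ 1).** The silyl dienol ether comes from γ-deprotonation of enal **4**. The enal comes from cross-metathesis of alkene **2** with **3**, and **2** from acid **1**.

## Alternatives that were turned down

**Alternative 1: masked o-quinone cycloadduct and anionic oxy-Cope rearrangement.**
- Disconnection: in the cis-decalin A1 (cis-fused 9,9-dimethoxy-4,5-dimethyloctal-3-en-8-one, target locants) C5–C6 is cut and C3–C8 is joined. This leads to the bicyclic carbinol A2 (3,3-dimethoxy-5,6-dimethyl-2-vinylbicyclo[2.2.2]oct-5-en-2-ol, vinyl syn to the dimethyl-substituted bridge).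
- Forward key step: the potassium alkoxide of A2 (KH, 18-crown-6) undergoes a [3,3] shift. The vinyl terminus bonds to C5, C3–C8 breaks, and the C8 enolate is released in a cis-fused decalin.
- For it: ring B arrives with a ketone on C8 and C9 at the ketone level as its ketal. That is the 8,9-dioxygenation the chosen route must build by a four-step transposition and a late enolate oxidation, so on this point the alternative is stronger. The quaternary C5 and the cis fusion come from a rigid bicycle.
- Against it: only C5 and C10 are set. C3 and C4 emerge as the C3=C4 double bond of A1, so O3 and H4 must be added later with face control. The free carbonyl sits on C8 while C9 must end as the alcohol, so the two oxygens have to be differentiated by extra redox steps. Masked o-quinone cycloadditions give racemates, so A2 needs a resolution or an auxiliary. The C7 side chain and its geometry are no easier.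
- Comparison: shorter to the bicycle and better on the ring B oxidation pattern. The chosen strategy instead sets four of the five stereocentres in one catalytic enantioselective step.

**Alternative 2: oxidative dearomatisation of a phenol with alkene capture.**
- Disconnection: C4–C5 and C3–O of the cross-conjugated dienone A3 (3-acetoxy-4,5-dimethyl bicyclic dienone with the C8 ketone) are cut back to the phenol A4 (4-methyl-3-[(E)-pent-3-en-1-yl]phenol).
- Forward key step: PhI(OAc)2 oxidises A4, the tethered E-alkene attacks the para carbon (C4–C5), and acetate traps C3 anti.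
- For it: two or three steps from a trivial phenol give a bicycle that already holds O3, both methyls and the C8 ketone, with C6=C7 placed for work at C7. In step economy it beats the chosen route clearly.
- Against it: an unactivated 1,2-disubstituted alkene is a weak nucleophile, and closure needs a secondary, unstabilised cation at C3. Capture of the oxidised phenol at C5 by acetate or solvent competes. The C4/C5 relation depends on a chair-versus-boat choice. C10 is left sp2 and must later be reduced face-selectively to the cis fusion, and chemoselectively against C6=C7. Enantiocontrol would rest on chiral aryl-iodine reagents, which are not secure for a carbocyclisation that forms a quaternary centre.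
- Comparison: much shorter on paper, but each stereochemical element (C4/C5, C10, absolute sense) is open. The chosen cycloaddition derives all of them from alkene geometry, an endo rule and one catalyst.

**Alternative 3: oxazole–alkyne cycloaddition to a furan, then unmasking.**
- Disconnection: C7–C8 and C11–C12 of the furan A5 (3,9-bis(silyloxy) furan-fused cis-decalin) are cut, with formal return of HCN. This gives the cyclohexane A6, which carries a but-2-ynyl group on C5 and a silyloxy(oxazol-5-yl)methyl group on C10.
- Forward key step: on heating, the alkyne adds across C2 and C5 of the oxazole and the adduct loses HCN, closing ring B and the 3-methylfuran together.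
- For it: the furan holds C7=C11 in a ring, so C12 and C8 are cis by construction, with both oxygens on the right carbons and C9 already oxygenated. On the alkene geometry it is as strong as butenolide **23** of the chosen route and reaches that point more directly.
- Against it: the key step creates no stereocentre. All five, including the quaternary C5 with three contiguous neighbours and C9, must be built beforehand on a monocyclic ring. The reaction needs high temperature. Unmasking requires oxidative opening of the furan and then reduction of only the C12 aldehyde beside the C8 enone, on a system that recloses to the furan under acid.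
- Comparison: it solves the ring B end elegantly and moves the real difficulty into A6. The chosen strategy spends its key step on the four ring A stereocentres and accepts a longer ring B endgame.

Key step: step 5

Convention: bicyclic compounds are named with the locants of **37** (β = face of C14); TBS = tert-butyldimethylsilyl.

Assumption: the (S)-oxazaborolidine is written for step 5; should it deliver the antipode of **9**, the (R)-catalyst is used instead, both being accessible.

Assumption: steps 11 and 12 may give any configuration at C7, C11 and C8; **19**–**25** are written without descriptors at these atoms, all of which become sp2 by step 16.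

## Steps

Step 1
Reactants: 1 hept-6-enoic acid
Product: 2 N-methoxy-N-methylhept-6-enamide
Conditions: CDI, CH2Cl2, rt; then MeNHOMe·HCl, rt
Reagents that add atoms: N,O-dimethylhydroxylamine hydrochloride, Cl.CNOC
Why: Acyl imidazolide formation and aminolysis (Weinreb amide synthesis); the amide later stops the vinyllithium addition at the ketone stage and is inert to metathesis and silylation.

Step 2
Reactants: 2 N-methoxy-N-methylhept-6-enamide; 3 (E)-but-2-enal
Product: 4 (E)-N-methoxy-N-methyl-8-oxooct-6-enamide
Conditions: 3 (5 equiv), second-generation Hoveyda–Grubbs catalyst RuCl2(H2IMes)(=CH–C6H4-2-O-i-Pr) (3 mol%), CH2Cl2, 40 °C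
Reagents that add atoms: none
Why: Olefin cross-metathesis of a terminal alkene with an enal; the conjugated product should form as the E isomer under thermodynamic control.

Step 3
Reactants: 4 (E)-N-methoxy-N-methyl-8-oxooct-6-enamide
Product: 5 (5E,7E)-8-(tert-butyldimethylsilyloxy)-N-methoxy-N-methylocta-5,7-dienamide
Conditions: TBSOTf, Et3N, CH2Cl2, −78 → 0 °C
Reagents that add atoms: tert-butyldimethylsilyl trifluoromethanesulfonate, CC(C)(C)[Si](C)(C)OS(=O)(=O)C(F)(F)F
Why: Soft enolisation: O-silylation of the s-trans enal and γ-deprotonation by the amine give the 1-silyloxy-1,3-diene; the E enol ether follows from the s-trans enal, and the new C5=C6 bond should form mainly E because the chain avoids the inside position during deprotonation. The amide is not enolised under these conditions.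

Step 4
Reactants: 5 (5E,7E)-8-(tert-butyldimethylsilyloxy)-N-methoxy-N-methylocta-5,7-dienamide; 6 (E)-2-bromobut-2-ene
Product: 8 (2E,8E,10E)-11-(tert-butyldimethylsilyloxy)-3-methylundeca-2,8,10-trien-4-one, via butenyllithium 7 (not isolated)
Conditions: 6, t-BuLi (2 equiv), Et2O, −78 °C; then 5, THF, −78 → −40 °C; H2O quench at −40 °C
Reagents that add atoms: none
Why: Bromine–lithium exchange proceeds with retention of the alkene geometry, and the stable tetrahedral adduct of the N-methoxy-N-methylamide releases the tiglyl ketone only on work-up (Weinreb ketone synthesis), so neither over-addition nor loss of the cis-dimethyl geometry is expected. The silyl dienol ether tolerates the organolithium at low temperature and the basic quench.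

Step 5
Reactants: 8 (2E,8E,10E)-11-(tert-butyldimethylsilyloxy)-3-methylundeca-2,8,10-trien-4-one
Product: 9 3α-(tert-butyldimethylsilyloxy)-4β,5β-dimethyl-10βH-cis-octal-1-en-6-one (3R,4R,5S,10S)
Conditions: (S)-3,3-diphenyl-1-(o-tolyl)tetrahydro-1H,3H-pyrrolo[1,2-c][1,3,2]oxazaborole (20 mol%), Tf2NH (17 mol%), CH2Cl2, −78 → −20 °C
Reagents that add atoms: none
Why: The oxazaborolidinium ion binds the C6 carbonyl and lowers the LUMO of the tiglyl C4=C5 bond, and the (E,E)-silyloxydiene adds in a concerted, asynchronous [4+2] cycloaddition; the closest known reactions are the Lewis-acid-promoted type 1 intramolecular Diels–Alder closure of 1,7,9-decatrien-3-ones to cis-octalones and oxazaborolidinium-catalysed cycloadditions of enones. Ring A closes as the new cyclohexene through C3–C4 and C5–C10, all six of its atoms coming from diene and dienophile, and ring B closes as the six-membered tether ring C5–C6–C7–C8–C9–C10 when the fusion bond C5–C10 forms. C4 and C5 are set by suprafacial addition to the E-configured tiglyl unit (methyls cis), and C3 and C10 by suprafacial addition to the E,E-diene (C3–O and C10–C9 cis). The two pairs are linked by the endo position of the tether carbonyl, which puts C6 cis to C9 and to O3 and so gives the cis fusion and O3 trans to the C4 methyl. The absolute sense comes from the catalyst, which shields one enantiotopic face of the bound enone. The step needs endo over exo selectivity, which a Lewis-acid-bound carbonyl inside a four-atom tether favours, face selectivity, which rests on the catalyst alone, and survival of the silyl dienol ether, for which the catalyst is made with a deficit of Tf2NH so that no free acid remains. The regiochemistry is fixed by the tether, which joins the oxygen-bearing diene terminus to the β-carbon against the usual polarity preference, so the rate relies on intramolecularity and Lewis acid activation more than on the donor.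

Step 6
Reactants: 9 3α-(tert-butyldimethylsilyloxy)-4β,5β-dimethyl-10βH-cis-octal-1-en-6-one
Product: 10 3α-(tert-butyldimethylsilyloxy)-4β,5β-dimethyl-10βH-cis-decalin-6-one
Conditions: H2 (1 atm), 5% Rh/Al2O3, EtOAc, rt
Reagents that add atoms: none
Why: Heterogeneous hydrogenation of the cis-disubstituted C1=C2 bond; rhodium on alumina is chosen because it rarely cleaves or isomerises allylic silyl ethers, and no stereocentre is created.

Step 7
Reactants: 10 3α-(tert-butyldimethylsilyloxy)-4β,5β-dimethyl-10βH-cis-decalin-6-one
Product: 12 3α-(tert-butyldimethylsilyloxy)-4β,5β-dimethyl-10βH-cis-octal-7-en-6-one, via trimethylsilyl enol ether 11 (not isolated)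
Conditions: LiN(i-Pr)2, TMSCl, THF, −78 °C; then Pd(OAc)2 (1.1 equiv), MeCN, rt
Reagents that add atoms: none
Why: Saegusa–Ito dehydrogenation; C5 is quaternary, so the enol ether can only form toward C7, and the divalent palladium enolate loses the C8 hydrogen to give the C7=C8 enone.

Step 8
Reactants: 12 3α-(tert-butyldimethylsilyloxy)-4β,5β-dimethyl-10βH-cis-octal-7-en-6-one
Product: 13 7β,8β-epoxy-3α-(tert-butyldimethylsilyloxy)-4β,5β-dimethyl-10βH-cis-decalin-6-one
Conditions: 30% H2O2, NaOH, MeOH, 0 °C
Reagents that add atoms: hydrogen peroxide, OO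
Why: Nucleophilic (Weitz–Scheffer) epoxidation of the enone; hydroperoxide should add to C8 from the convex β face, but the epoxide configuration is erased two steps later.

Step 9
Reactants: 13 7β,8β-epoxy-3α-(tert-butyldimethylsilyloxy)-4β,5β-dimethyl-10βH-cis-decalin-6-one
Product: 15 3α-(tert-butyldimethylsilyloxy)-4β,5β-dimethyl-10βH-cis-octal-6-en-8β-ol, via epoxy hydrazone 14 (not isolated)
Conditions: N2H4·H2O, AcOH (cat.), MeOH, 0 °C → rt
Reagents that add atoms: none
Why: Wharton transposition: the hydrazone opens the epoxide to an alkenyl diazene, which loses dinitrogen and leaves the C6=C7 alkene and the C8 alcohol, so the oxygen has moved from C6 to C8.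

Step 10
Reactants: 15 3α-(tert-butyldimethylsilyloxy)-4β,5β-dimethyl-10βH-cis-octal-6-en-8β-ol
Product: 16 3α-(tert-butyldimethylsilyloxy)-4β,5β-dimethyl-10βH-cis-octal-6-en-8-one
Conditions: Dess–Martin periodinane, CH2Cl2, rt
Reagents that add atoms: none
Why: Oxidation of the secondary allylic alcohol to the enone with a hypervalent iodine reagent; nothing else in 15 is oxidisable.

Step 11
Reactants: 16 3α-(tert-butyldimethylsilyloxy)-4β,5β-dimethyl-10βH-cis-octal-6-en-8-one; 17 ethyl pyruvate
Product: 19 ethyl 2-hydroxy-2-[3α-(tert-butyldimethylsilyloxy)-4β,5β-dimethyl-8-oxo-10βH-cis-decalin-7-yl]propanoate, via lithium enolate 18 (not isolated)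
Conditions: LiBH(s-Bu)3 (1.05 equiv), THF, −78 °C; then 17, −78 °C; aq. NH4Cl
Reagents that add atoms: none
Why: Conjugate hydride addition to C6 gives the C7–C8 enolate regiospecifically (reductive aldol), and this enolate adds to the ketone carbonyl of the α-keto ester. Both new centres (C7, C11) become sp2 in step 13, so their configuration does not matter.

Step 12
Reactants: 19 ethyl 2-hydroxy-2-[3α-(tert-butyldimethylsilyloxy)-4β,5β-dimethyl-8-oxo-10βH-cis-decalin-7-yl]propanoate
Product: 21 3α-(tert-butyldimethylsilyloxy)-11-hydroxy-10βH-cis-eremophilan-12,8-olide, via dihydroxy ester 20 (not isolated)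
Conditions: NaBH4, CeCl3·7H2O, MeOH, −40 °C; then pyridinium p-toluenesulfonate (cat.), toluene, 60 °C
Reagents that add atoms: none
Why: Ketone reduction under nearly neutral conditions, which suppress retro-aldol cleavage, followed by five-membered lactonisation of the C8 hydroxyl onto the ester. This ring later holds C12 and O8 on the same side of C7=C11.

Step 13
Reactants: 21 3α-(tert-butyldimethylsilyloxy)-11-hydroxy-10βH-cis-eremophilan-12,8-olide
Product: 23 3α-(tert-butyldimethylsilyloxy)-10βH-cis-eremophil-7(11)-en-12,8-olide, via α-methylene lactone 22 (not isolated)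
Conditions: SOCl2, pyridine, CH2Cl2, 0 °C; then RhCl(PPh3)3 (cat.), Et3SiH (cat.), toluene, 90 °C
Reagents that add atoms: none
Why: E2 dehydration of the tertiary α-hydroxy lactone through its chlorosulfite gives the butenolide directly where H7 is anti to the leaving group and the exocyclic isomer 22 otherwise. Rhodium hydride addition–elimination then moves the exocyclic double bond of 22 into the ring, the conjugated tetrasubstituted position being the thermodynamic one.

Step 14
Reactants: 23 3α-(tert-butyldimethylsilyloxy)-10βH-cis-eremophil-7(11)-en-12,8-olide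
Product: 24 (7(11)Z)-3α-(tert-butyldimethylsilyloxy)-10βH-cis-eremophil-7(11)-ene-8,12-diol
Conditions: i-Bu2AlH (4 equiv), CH2Cl2, −78 → 0 °C; aq. potassium sodium tartrate
Reagents that add atoms: none
Why: Hydride reduction of the butenolide through the lactol to the 2-ene-1,4-diol; the alkene geometry is that of the lactone ring, so C12 is necessarily cis to C8.

Step 15
Reactants: 24 (7(11)Z)-3α-(tert-butyldimethylsilyloxy)-10βH-cis-eremophil-7(11)-ene-8,12-diol
Product: 25 (7(11)Z)-12-(allyloxycarbonyloxy)-3α-(tert-butyldimethylsilyloxy)-10βH-cis-eremophil-7(11)-en-8-ol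
Conditions: allyl chloroformate (1.1 equiv), pyridine, CH2Cl2, −40 → 0 °C
Reagents that add atoms: allyl chloroformate, C=CCOC(=O)Cl
Why: Carbonate formation at the unhindered primary allylic hydroxyl in preference to the secondary C8 hydroxyl beside the tetrasubstituted alkene; the product is oxidised without delay so that the carbonate cannot migrate to O8.

Step 16
Reactants: 25 (7(11)Z)-12-(allyloxycarbonyloxy)-3α-(tert-butyldimethylsilyloxy)-10βH-cis-eremophil-7(11)-en-8-ol
Product: 26 (7(11)Z)-12-(allyloxycarbonyloxy)-3α-(tert-butyldimethylsilyloxy)-10βH-cis-eremophil-7(11)-en-8-one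
Conditions: Dess–Martin periodinane, CH2Cl2, 0 °C → rt
Reagents that add atoms: none
Why: Oxidation of the remaining secondary allylic alcohol regenerates the C8 ketone, now conjugated with the Z-configured C7=C11 bond; the C8 epimers converge here.

Step 17
Reactants: 26 (7(11)Z)-12-(allyloxycarbonyloxy)-3α-(tert-butyldimethylsilyloxy)-10βH-cis-eremophil-7(11)-en-8-one
Product: 28 (7(11)Z)-12-(allyloxycarbonyloxy)-3α-(tert-butyldimethylsilyloxy)-9β-hydroxy-10βH-cis-eremophil-7(11)-en-8-one, via lithium enolate 27 (not isolated)
Conditions: LiN(SiMe3)2, THF, −78 °C; then 2-(phenylsulfonyl)-3-phenyloxaziridine, −78 °C; aq. NH4Cl at −78 °C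
Reagents that add atoms: 2-(phenylsulfonyl)-3-phenyloxaziridine, O=S(=O)(c1ccccc1)N1OC1c1ccccc1
Why: Kinetic deprotonation of the α-alkylidene ketone at the α′ carbon C9, then oxidation of the cross-conjugated enolate by the N-sulfonyloxaziridine (enolate hydroxylation). In the favoured conformer (O3 and C15 equatorial) the C4–C5 bond is axial on ring B and screens the α face of C9, so oxygen should enter from the convex β face, cis to H10; the β alcohol is also the equatorial, more stable epimer.

Step 18
Reactants: 28 (7(11)Z)-12-(allyloxycarbonyloxy)-3α-(tert-butyldimethylsilyloxy)-9β-hydroxy-10βH-cis-eremophil-7(11)-en-8-one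
Product: 29 (7(11)Z)-9β,12-bis(allyloxycarbonyloxy)-3α-(tert-butyldimethylsilyloxy)-10βH-cis-eremophil-7(11)-en-8-one
Conditions: allyl chloroformate, pyridine, DMAP (cat.), CH2Cl2, 0 °C → rt
Reagents that add atoms: allyl chloroformate, C=CCOC(=O)Cl
Why: Acylation of the secondary α-ketol hydroxyl, which must be masked before O3 is acylated.

Step 19
Reactants: 29 (7(11)Z)-9β,12-bis(allyloxycarbonyloxy)-3α-(tert-butyldimethylsilyloxy)-10βH-cis-eremophil-7(11)-en-8-one
Product: 30 (7(11)Z)-9β,12-bis(allyloxycarbonyloxy)-3α-hydroxy-10βH-cis-eremophil-7(11)-en-8-one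
Conditions: HF·pyridine, pyridine, THF, 0 °C → rt
Reagents that add atoms: none
Why: Fluoride-mediated cleavage of the silyl ether; the allyl carbonates, the enone and the α-acyloxy ketone are stable to buffered HF, and with O12 acylated the enone cannot close to a furan.

Step 20
Reactants: 31 (E)-non-3-en-2-one; 32 triethyl (E)-4-phosphonobut-2-enoate
Product: 33 ethyl (2E,4E,6E)-5-methyldodeca-2,4,6-trienoate
Conditions: NaH, THF, 0 °C → rt
Reagents that add atoms: none
Why: Vinylogous Horner–Wadsworth–Emmons olefination of the methyl ketone, which forms C4=C5 and brings in C2=C3 as E. The 4E isomer should predominate; the 4Z isomer is removed by chromatography here or by crystallisation of 34.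

Step 21
Reactants: 33 ethyl (2E,4E,6E)-5-methyldodeca-2,4,6-trienoate
Product: 34 (2E,4E,6E)-5-methyldodeca-2,4,6-trienoic acid
Conditions: LiOH, THF/MeOH/H2O, rt, dark; then 1 M HCl to pH 3
Reagents that add atoms: lithium hydroxide, [Li+].[OH-]
Why: Saponification of the ethyl ester; the triene is stable to aqueous hydroxide at room temperature in the dark.

Step 22
Reactants: 30 (7(11)Z)-9β,12-bis(allyloxycarbonyloxy)-3α-hydroxy-10βH-cis-eremophil-7(11)-en-8-one; 34 (2E,4E,6E)-5-methyldodeca-2,4,6-trienoic acid
Product: 36 (7(11)Z)-9β,12-bis(allyloxycarbonyloxy)-8-oxo-10βH-cis-eremophil-7(11)-en-3α-yl (2E,4E,6E)-5-methyldodeca-2,4,6-trienoate, via mixed anhydride 35 (not isolated)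
Conditions: 34, 2,4,6-trichlorobenzoyl chloride, Et3N, THF, rt; then 30, DMAP, toluene, rt
Reagents that add atoms: none
Why: Yamaguchi esterification; the equatorial C3 hydroxyl is the only free hydroxyl, and the conjugated acyl group is transferred through the acylpyridinium ion without touching the carbonates.

Step 23
Reactants: 36 (7(11)Z)-9β,12-bis(allyloxycarbonyloxy)-8-oxo-10βH-cis-eremophil-7(11)-en-3α-yl (2E,4E,6E)-5-methyldodeca-2,4,6-trienoate
Product: 37 (3R,4R,5R,9R,10S;7(11)Z)-9β,12-dihydroxy-8-oxo-10βH-cis-eremophil-7(11)-en-3α-yl (2E,4E,6E)-5-methyldodeca-2,4,6-trienoate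
Conditions: Pd(PPh3)4 (5 mol%), dimedone, THF, rt, dark
Reagents that add atoms: none
Why: Zerovalent palladium ionises both allyl carbonates to π-allyl complexes, the carbonate monoesters lose CO2, and dimedone takes up the allyl groups. O9 and O12 are thus freed at neutral pH, without acid (no furan), base (no ketol shift) or hydride (ester intact).

## Compound list

1 | hept-6-enoic acid | C=CCCCCC(=O)O | starting material
2 | N-methoxy-N-methylhept-6-enamide | C=CCCCCC(=O)N(C)OC | intermediate
3 | (E)-but-2-enal (crotonaldehyde) | C/C=C/C=O | starting material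
4 | (E)-N-methoxy-N-methyl-8-oxooct-6-enamide | O=C/C=C/CCCCC(=O)N(C)OC | intermediate
5 | (5E,7E)-8-(tert-butyldimethylsilyloxy)-N-methoxy-N-methylocta-5,7-dienamide | CON(C)C(=O)CCC/C=C/C=C/O[Si](C)(C)C(C)(C)C | intermediate
6 | (E)-2-bromobut-2-ene (methyl groups cis) | C/C=C(\C)Br | starting material
7 | but-2-en-2-yllithium, methyl groups cis as in 6 (Z by the sequence rule) | C/C=C(\C)[Li] | intermediate
8 | (2E,8E,10E)-11-(tert-butyldimethylsilyloxy)-3-methylundeca-2,8,10-trien-4-one | C/C=C(\C)C(=O)CCC/C=C/C=C/O[Si](C)(C)C(C)(C)C | intermediate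
9 | (3R,4R,5S,10S)-3α-(tert-butyldimethylsilyloxy)-4β,5β-dimethyl-10βH-cis-octal-1-en-6-one | CC(C)(C)[Si](C)(C)O[C@@H]1C=C[C@@H]2CCCC(=O)[C@]2(C)[C@H]1C | intermediate
10 | 3α-(tert-butyldimethylsilyloxy)-4β,5β-dimethyl-10βH-cis-decalin-6-one | CC(C)(C)[Si](C)(C)O[C@@H]1CC[C@@H]2CCCC(=O)[C@]2(C)[C@H]1C | intermediate
11 | 6-trimethylsilyl enol ether of 10 (C6=C7) | CC(C)(C)[Si](C)(C)O[C@@H]1CC[C@@H]2CCC=C(O[Si](C)(C)C)[C@]2(C)[C@H]1C | intermediate
12 | 3α-(tert-butyldimethylsilyloxy)-4β,5β-dimethyl-10βH-cis-octal-7-en-6-one | CC(C)(C)[Si](C)(C)O[C@@H]1CC[C@@H]2CC=CC(=O)[C@]2(C)[C@H]1C | intermediate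
13 | 7β,8β-epoxy-3α-(tert-butyldimethylsilyloxy)-4β,5β-dimethyl-10βH-cis-decalin-6-one | CC(C)(C)[Si](C)(C)O[C@@H]1CC[C@@H]2C[C@H]3O[C@H]3C(=O)[C@]2(C)[C@H]1C | intermediate
14 | C6 hydrazone of 13 | CC(C)(C)[Si](C)(C)O[C@@H]1CC[C@@H]2C[C@H]3O[C@H]3C(=NN)[C@]2(C)[C@H]1C | intermediate
15 | 3α-(tert-butyldimethylsilyloxy)-4β,5β-dimethyl-10βH-cis-octal-6-en-8β-ol | CC(C)(C)[Si](C)(C)O[C@@H]1CC[C@@H]2C[C@@H](O)C=C[C@]2(C)[C@H]1C | intermediate
16 | 3α-(tert-butyldimethylsilyloxy)-4β,5β-dimethyl-10βH-cis-octal-6-en-8-one | CC(C)(C)[Si](C)(C)O[C@@H]1CC[C@@H]2CC(=O)C=C[C@]2(C)[C@H]1C | intermediate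
17 | ethyl pyruvate | CCOC(=O)C(C)=O | starting material
18 | lithium C7=C8 enolate of the 8-ketone | CC(C)(C)[Si](C)(C)O[C@@H]1CC[C@@H]2CC(O[Li])=CC[C@]2(C)[C@H]1C | intermediate
19 | ethyl 2-hydroxy-2-[3α-(tert-butyldimethylsilyloxy)-4β,5β-dimethyl-8-oxo-10βH-cis-decalin-7-yl]propanoate (mixture at C7 and C11) | CC(C)(C)[Si](C)(C)O[C@@H]1CC[C@@H]2CC(=O)C(C(C)(O)C(=O)OCC)C[C@]2(C)[C@H]1C | intermediate
20 | ethyl 2-hydroxy-2-[3α-(tert-butyldimethylsilyloxy)-8-hydroxy-4β,5β-dimethyl-10βH-cis-decalin-7-yl]propanoate (mixture at C7, C8, C11) | CC(C)(C)[Si](C)(C)O[C@@H]1CC[C@@H]2CC(O)C(C(C)(O)C(=O)OCC)C[C@]2(C)[C@H]1C | intermediate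
21 | 3α-(tert-butyldimethylsilyloxy)-11-hydroxy-10βH-cis-eremophilan-12,8-olide (mixture at C7, C8, C11) | CC(C)(C)[Si](C)(C)O[C@@H]1CC[C@@H]2CC3OC(=O)C(C)(O)C3C[C@]2(C)[C@H]1C | intermediate
22 | 3α-(tert-butyldimethylsilyloxy)-10βH-cis-eremophil-11(13)-en-12,8-olide (mixture at C7, C8) | CC(C)(C)[Si](C)(C)O[C@@H]1CC[C@@H]2CC3OC(=O)C(=C)C3C[C@]2(C)[C@H]1C | intermediate
23 | 3α-(tert-butyldimethylsilyloxy)-10βH-cis-eremophil-7(11)-en-12,8-olide (C8 epimers) | CC(C)(C)[Si](C)(C)O[C@@H]1CC[C@@H]2CC3OC(=O)C(C)=C3C[C@]2(C)[C@H]1C | intermediate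
24 | (7(11)Z)-3α-(tert-butyldimethylsilyloxy)-10βH-cis-eremophil-7(11)-ene-8,12-diol (C8 epimers) | CC(C)(C)[Si](C)(C)O[C@@H]1CC[C@@H]2CC(O)/C(=C(/C)CO)C[C@]2(C)[C@H]1C | intermediate
25 | (7(11)Z)-12-(allyloxycarbonyloxy)-3α-(tert-butyldimethylsilyloxy)-10βH-cis-eremophil-7(11)-en-8-ol (C8 epimers) | CC(C)(C)[Si](C)(C)O[C@@H]1CC[C@@H]2CC(O)/C(=C(/C)COC(=O)OCC=C)C[C@]2(C)[C@H]1C | intermediate
26 | (7(11)Z)-12-(allyloxycarbonyloxy)-3α-(tert-butyldimethylsilyloxy)-10βH-cis-eremophil-7(11)-en-8-one | CC(C)(C)[Si](C)(C)O[C@@H]1CC[C@@H]2CC(=O)/C(=C(/C)COC(=O)OCC=C)C[C@]2(C)[C@H]1C | intermediate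
27 | lithium C8=C9 enolate of 26 | CC(C)(C)[Si](C)(C)O[C@@H]1CC[C@@H]2C=C(O[Li])/C(=C(/C)COC(=O)OCC=C)C[C@]2(C)[C@H]1C | intermediate
28 | (7(11)Z)-12-(allyloxycarbonyloxy)-3α-(tert-butyldimethylsilyloxy)-9β-hydroxy-10βH-cis-eremophil-7(11)-en-8-one | CC(C)(C)[Si](C)(C)O[C@@H]1CC[C@@H]2[C@@H](O)C(=O)/C(=C(/C)COC(=O)OCC=C)C[C@]2(C)[C@H]1C | intermediate
29 | (7(11)Z)-9β,12-bis(allyloxycarbonyloxy)-3α-(tert-butyldimethylsilyloxy)-10βH-cis-eremophil-7(11)-en-8-one | CC(C)(C)[Si](C)(C)O[C@@H]1CC[C@@H]2[C@@H](OC(=O)OCC=C)C(=O)/C(=C(/C)COC(=O)OCC=C)C[C@]2(C)[C@H]1C | intermediate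
30 | (7(11)Z)-9β,12-bis(allyloxycarbonyloxy)-3α-hydroxy-10βH-cis-eremophil-7(11)-en-8-one | O[C@@H]1CC[C@@H]2[C@@H](OC(=O)OCC=C)C(=O)/C(=C(/C)COC(=O)OCC=C)C[C@]2(C)[C@H]1C | intermediate
31 | (E)-non-3-en-2-one | CCCCC/C=C/C(C)=O | starting material
32 | triethyl (E)-4-phosphonobut-2-enoate | CCOC(=O)/C=C/CP(=O)(OCC)OCC | starting material
33 | ethyl (2E,4E,6E)-5-methyldodeca-2,4,6-trienoate | CCCCC/C=C/C(C)=C/C=C/C(=O)OCC | intermediate
34 | (2E,4E,6E)-5-methyldodeca-2,4,6-trienoic acid | CCCCC/C=C/C(C)=C/C=C/C(=O)O | intermediate
35 | (2E,4E,6E)-5-methyldodeca-2,4,6-trienoic 2,4,6-trichlorobenzoic anhydride | CCCCC/C=C/C(C)=C/C=C/C(=O)OC(=O)c1c(Cl)cc(Cl)cc1Cl | intermediate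
36 | (7(11)Z)-9β,12-bis(allyloxycarbonyloxy)-8-oxo-10βH-cis-eremophil-7(11)-en-3α-yl (2E,4E,6E)-5-methyldodeca-2,4,6-trienoate | CCCCC/C=C/C(C)=C/C=C/C(=O)O[C@@H]1CC[C@@H]2[C@@H](OC(=O)OCC=C)C(=O)/C(=C(/C)COC(=O)OCC=C)C[C@]2(C)[C@H]1C | intermediate
37 | (3R,4R,5R,9R,10S;7(11)Z)-9β,12-dihydroxy-8-oxo-10βH-cis-eremophil-7(11)-en-3α-yl (2E,4E,6E)-5-methyldodeca-2,4,6-trienoate | CCCCC/C=C/C(C)=C/C=C/C(=O)O[C@@H]1CC[C@@H]2[C@@H](O)C(=O)/C(=C(/C)CO)C[C@]2(C)[C@H]1C | target

## Step count and least certain steps

Total: 23 steps. Longest linear sequence: 21 steps (steps 1–19, 22 and 23, from **1**); the side-chain branch is steps 20 and 21.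

**Step 5 (key step).**
- What may go wrong: slow cycloaddition, because the dienophile is trisubstituted and the tether joins the oxygen-bearing diene terminus to the β-carbon, so the donor helps less than in an intermolecular case. Protodesilylation of the dienol ether by the strongly acidic catalyst. A stepwise vinylogous Mukaiyama–Michael closure to a seven-membered ring. Poor enantiofacial discrimination, because a tiglyl ketone offers the catalyst less organisation than an α-unsubstituted enone.
- Fallback (from **8**, back at **9**): cyclise without a chiral catalyst (Me2AlCl, CH2Cl2, −78 → −20 °C, or toluene at reflux with a radical inhibitor) and resolve. This should give **9** together with its antipode ent-9 F1. Bu4NF/AcOH releases the allylic alcohol 3α-hydroxy-4β,5β-dimethyl-10βH-cis-octal-1-en-6-one F2 and its antipode ent-alcohol F3. Esterification with (S)-O-methylmandelic acid (DCC, cat. DMAP, 0 °C) gives the diastereomeric esters, the (S)-O-methylmandelate of the wanted alcohol F4 and the (S)-O-methylmandelate of the antipode F5, which are separated by chromatography or crystallisation. Methanolysis of F4 (K2CO3, MeOH) returns F2, and TBSOTf/2,6-lutidine returns **9**.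

**Step 3.**
- What may go wrong: partial formation of the 5Z diene through deprotonation of the rotamer with the chain inside. The 5Z isomer cannot reach the s-cis geometry and is dead weight in step 5.
- Fallback (from **4**, back at **5**): replace stereoselective enolisation by stereoconvergence. The crude diene mixture is equilibrated toward the E,E isomer by a thiyl radical chain (PhSSPh cat., light, hexane), the thermodynamic preference for the E,E diene doing the work. Whatever 5Z material survives is carried through step 4 and left behind in step 5, where it does not cyclise. This fallback makes no new compound (F0).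

**Step 9.**
- What may go wrong: slow hydrazone formation at the neopentyl C6 carbonyl, so that epoxide opening by hydrazine or reduction competes with the Wharton fragmentation.
- Fallback (from **10**, back at **16**): KN(SiMe3)2 and PhNTf2 convert **10** into the C6 enol triflate F6. Reduction with Pd(OAc)2/PPh3, HCO2H and Bu3N gives the alkene 3α-(tert-butyldimethylsilyloxy)-4β,5β-dimethyl-10βH-cis-octal-6-ene F7. Allylic oxidation (CrO3·3,5-dimethylpyrazole, CH2Cl2, −20 °C) at C8, the only allylic CH2, gives **16**.

**Step 11.**
- What may go wrong: 1,2-reduction instead of conjugate reduction, because C6 is next to the quaternary C5. Proton transfer from the pyruvate methyl to the enolate. Retro-aldol loss of the tertiary aldolate.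
- Fallback (from **16**, back at **19**): separate the two events. Et3SiH with RhCl(PPh3)3 (cat.) gives, by 1,4-hydrosilylation, the triethylsilyl enol ether F8. A Mukaiyama aldol addition of F8 to **17** (TiCl4, CH2Cl2, −78 °C) gives **19**.

**Step 17.**
- What may go wrong: attack of the oxidant on the α face if ring B reacts through the other half-chair, γ-deprotonation at C12, or transfer of the C12 carbonate to the new alkoxide.
- Fallback (from **26**, back at **28**): if the α alcohol, the 9α-hydroxy epimer of 28 F9, is the main product, it is inverted. Mitsunobu reaction with chloroacetic acid (PPh3, diisopropyl azodicarboxylate) gives the 9β-chloroacetate F10. Thiourea and NaHCO3 in ethanol remove the chloroacetyl group without touching the allyl carbonate and give **28**.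

## Further compounds

F1 | step 5 | ent-9, (3S,4S,5R,10R)-3-(tert-butyldimethylsilyloxy)-4,5-dimethyl-cis-octal-1-en-6-one | CC(C)(C)[Si](C)(C)O[C@H]1C=C[C@H]2CCCC(=O)[C@@]2(C)[C@@H]1C
F2 | step 5 | 3α-hydroxy-4β,5β-dimethyl-10βH-cis-octal-1-en-6-one (desilylated 9) | O[C@@H]1C=C[C@@H]2CCCC(=O)[C@]2(C)[C@H]1C
F3 | step 5 | antipode of F2 | O[C@H]1C=C[C@H]2CCCC(=O)[C@@]2(C)[C@@H]1C
F4 | step 5 | (S)-2-methoxy-2-phenylacetate of F2 | CO[C@@H](c1ccccc1)C(=O)O[C@@H]1C=C[C@@H]2CCCC(=O)[C@]2(C)[C@H]1C
F5 | step 5 | (S)-2-methoxy-2-phenylacetate of F3 | CO[C@@H](c1ccccc1)C(=O)O[C@H]1C=C[C@H]2CCCC(=O)[C@@]2(C)[C@@H]1C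
F0 | step 3 | none | none
F6 | step 9 | 3α-(tert-butyldimethylsilyloxy)-4β,5β-dimethyl-10βH-cis-octal-6-en-6-yl trifluoromethanesulfonate | CC(C)(C)[Si](C)(C)O[C@@H]1CC[C@@H]2CCC=C(OS(=O)(=O)C(F)(F)F)[C@]2(C)[C@H]1C
F7 | step 9 | 3α-(tert-butyldimethylsilyloxy)-4β,5β-dimethyl-10βH-cis-octal-6-ene | CC(C)(C)[Si](C)(C)O[C@@H]1CC[C@@H]2CCC=C[C@]2(C)[C@H]1C
F8 | step 11 | 8-triethylsilyl enol ether (C7=C8) of the 8-ketone | CC(C)(C)[Si](C)(C)O[C@@H]1CC[C@@H]2CC(O[Si](CC)(CC)CC)=CC[C@]2(C)[C@H]1C
F9 | step 17 | 9α-hydroxy epimer of 28 | CC(C)(C)[Si](C)(C)O[C@@H]1CC[C@@H]2[C@H](O)C(=O)/C(=C(/C)COC(=O)OCC=C)C[C@]2(C)[C@H]1C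
F10 | step 17 | 9β-chloroacetate of 28 | CC(C)(C)[Si](C)(C)O[C@@H]1CC[C@@H]2[C@@H](OC(=O)CCl)C(=O)/C(=C(/C)COC(=O)OCC=C)C[C@]2(C)[C@H]1C
A1 | alternative 1 | cis-fused 9,9-dimethoxy-4,5-dimethyloctal-3-en-8-one (target locants) | C1=C(C)[C@@]2(C)CCC(=O)C(OC)(OC)[C@H]2CC1
A2 | alternative 1 | 3,3-dimethoxy-5,6-dimethyl-2-vinylbicyclo[2.2.2]oct-5-en-2-ol, vinyl syn to the C5=C6 bridge | C=C[C@]1(O)C(OC)(OC)[C@H]2CC[C@@H]1C(C)=C2C
A3 | alternative 2 | 3-acetoxy-4,5-dimethyl bicyclic cross-conjugated dienone with the C8 ketone (target locants) | CC(=O)O[C@@H]1CCC2=CC(=O)C=C[C@]2(C)[C@H]1C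
A4 | alternative 2 | 4-methyl-3-[(E)-pent-3-en-1-yl]phenol | C/C=C/CCc1cc(O)ccc1C
A5 | alternative 3 | 3-(triethylsilyloxy)-9-(tert-butyldimethylsilyloxy) furan-fused cis-decalin (furan carbons C7, C8, C11, C12) | CC[Si](CC)(CC)O[C@@H]1CC[C@@H]2[C@@H](O[Si](C)(C)C(C)(C)C)c3occ(C)c3C[C@]2(C)[C@H]1C
A6 | alternative 3 | cyclohexane with 3-(triethylsilyloxy), 4,5-dimethyl, 5-(but-2-ynyl) and 10-[(tert-butyldimethylsilyloxy)(oxazol-5-yl)methyl] groups (target locants) | CC[Si](CC)(CC)O[C@@H]1CC[C@H]([C@@H](O[Si](C)(C)C(C)(C)C)c2cnco2)[C@](C)(CC#CC)[C@H]1C
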